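**Strategy.** Ring B is opened at C6–C7 and C9–C10 and ring A at C4–C5 (labdane numbering). In one flask an open-chain epoxy enal and a chiral allylboronate carrying the side chain are joined at C6–C7, and SnCl4 then folds the resulting epoxy triene into rings A and B, setting C4, C5 and C10. The step exploits the homoallylic C6 carbinol/C8=C9 olefin of ring B and the C3-oxygenated trans-fused A/B system with its C10 quaternary methyl. Both secondary hydroxyl groups (C3, C6) emerge equatorial and are inverted together by oxidation and hydride reduction; the silyl ether and methyl ester are cleaved last.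

Key step: step 13

Remark: labdane numbering is used for all intermediates (C17 on C8, C18/C19 on C4, C20 on C10), and the sense of induction of the copper–bisphosphine catalyst in step 12 is assumed as written; the ligand antipode is taken should it prove opposite.

Step 1
Reactants: 1 geraniol
Product: 2 geranyl 4-methoxybenzyl ether
Conditions: NaH, 4-methoxybenzyl chloride, Bu4NI (cat.), THF–DMF, 0 °C to rt
Reagents that add atoms: 4-methoxybenzyl chloride, COc1ccc(CCl)cc1
Why: Williamson etherification of the primary allylic alkoxide with the benzylic chloride should proceed cleanly; no stereocenter is formed.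

Step 2
Reactants: 2 geranyl 4-methoxybenzyl ether
Product: 3 (E)-6,7-epoxygeranyl 4-methoxybenzyl ether (racemic at the oxirane CH)
Conditions: mCPBA, NaHCO3, CH2Cl2, −20 to 0 °C
Reagents that add atoms: 3-chloroperoxybenzoic acid, O=C(OO)c1cccc(Cl)c1
Why: Prilezhaev epoxidation should take the more electron-rich terminal olefin, the 2,3-olefin being deactivated by the allylic ether oxygen; the new center is racemic and is removed in step 3.

Step 3
Reactants: 3 (E)-6,7-epoxygeranyl 4-methoxybenzyl ether
Product: 4 (4E)-6-[(4-methoxybenzyl)oxy]-4-methylhex-4-enal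
Conditions: H5IO6, THF–H2O, 0 °C
Reagents that add atoms: none
Why: Acid-catalysed hydrolysis of the epoxide (water enters at the tertiary carbon, so the aldehyde keeps the oxirane oxygen) and Malaprade cleavage of the glycol should give the aldehyde and acetone.

Step 4
Reactants: 4 (4E)-6-[(4-methoxybenzyl)oxy]-4-methylhex-4-enal; 5 methyl 2-[bis(2,2,2-trifluoroethoxy)phosphoryl]propanoate
Product: 6 methyl (2Z,6E)-8-[(4-methoxybenzyl)oxy]-2,6-dimethylocta-2,6-dienoate
Conditions: KN(SiMe3)2, 18-crown-6, THF, −78 °C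
Reagents that add atoms: none
Why: Still–Gennari olefination (trifluoroethyl phosphonate, dissociated potassium base) should give the (Z)-trisubstituted enoate under kinetic control, placing the future C19 carbon cis to the chain.

Step 5
Reactants: 6 methyl (2Z,6E)-8-[(4-methoxybenzyl)oxy]-2,6-dimethylocta-2,6-dienoate
Product: 7 (2Z,6E)-8-[(4-methoxybenzyl)oxy]-2,6-dimethylocta-2,6-dien-1-ol
Conditions: i-Bu2AlH, CH2Cl2, −78 °C; aq. KNaC4H4O6
Reagents that add atoms: none
Why: 1,2-Reduction of the enoate by the aluminium hydride at low temperature should give the allylic alcohol without touching the olefins or the benzyl ether.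

Step 6
Reactants: 7 (2Z,6E)-8-[(4-methoxybenzyl)oxy]-2,6-dimethylocta-2,6-dien-1-ol
Product: 8 [(2R,3S)-3-{(3E)-5-[(4-methoxybenzyl)oxy]-3-methylpent-3-en-1-yl}-2-methyloxiran-2-yl]methanol
Conditions: Ti(OiPr)4 (cat.), D-(−)-diethyl tartrate (cat.), t-BuOOH, 4 Å molecular sieves, CH2Cl2, −20 °C
Reagents that add atoms: tert-butyl hydroperoxide, CC(C)(C)OO
Why: Sharpless asymmetric epoxidation is chemoselective for the allylic alcohol and, with the D-(−)-tartrate, should deliver oxygen to the face that gives C3 S and C4 R (labdane numbering).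

Step 7
Reactants: 8 epoxy alcohol
Product: 9 tert-butyl{[(2R,3S)-3-{(3E)-5-[(4-methoxybenzyl)oxy]-3-methylpent-3-en-1-yl}-2-methyloxiran-2-yl]methoxy}diphenylsilane
Conditions: t-BuPh2SiCl, imidazole, DMF, rt
Reagents that add atoms: tert-butyl(chloro)diphenylsilane, CC(C)(C)[Si](Cl)(c1ccccc1)c1ccccc1
Why: Silylation of the primary alcohol gives an ether that has no carbonyl group to assist epoxide opening and that survives Lewis acids.

Step 8
Reactants: 9 silyl ether
Product: 10 (2E)-5-[(2S,3R)-3-({[tert-butyl(diphenyl)silyl]oxy}methyl)-3-methyloxiran-2-yl]-3-methylpent-2-en-1-ol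
Conditions: DDQ, CH2Cl2–pH 7 phosphate buffer, 0 °C
Reagents that add atoms: none
Why: Oxidative cleavage of the 4-methoxybenzyl ether (hydride abstraction by DDQ, hydrolysis of the oxocarbenium ion) should leave the silyl ether, the epoxide and the olefin intact.

Step 9
Reactants: 10 allylic alcohol
Product: 11 (2E)-5-[(2S,3R)-3-({[tert-butyl(diphenyl)silyl]oxy}methyl)-3-methyloxiran-2-yl]-3-methylpent-2-enal
Conditions: MnO2, CH2Cl2, rt
Reagents that add atoms: none
Why: MnO2 oxidizes the allylic alcohol selectively to the (E)-enal without olefin isomerization.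

Step 10
Reactants: 12 methyl (2E)-3,7-dimethylocta-2,6-dienoate (methyl geranate)
Product: 13 methyl (2E,6E)-8-hydroxy-3,7-dimethylocta-2,6-dienoate
Conditions: SeO2 (cat.), t-BuOOH, salicylic acid (cat.), CH2Cl2, rt
Reagents that add atoms: tert-butyl hydroperoxide (oxygen relayed by SeO2), CC(C)(C)OO
Why: Riley allylic oxidation (ene reaction, then 2,3-sigmatropic shift) of the electron-rich distal olefin should functionalize the (E)-methyl group; the conjugated olefin is inert.

Step 11
Reactants: 13 methyl (2E,6E)-8-hydroxy-3,7-dimethylocta-2,6-dienoate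
Product: 14 methyl (2E,6E)-8-[(methoxycarbonyl)oxy]-3,7-dimethylocta-2,6-dienoate
Conditions: ClCO2Me, pyridine, CH2Cl2, 0 °C
Reagents that add atoms: methyl chloroformate, COC(=O)Cl
Why: Acylation of the primary allylic alcohol gives the carbonate leaving group needed for copper-catalysed allylic substitution.

Step 12
Reactants: 14 allylic carbonate
Product: 15 methyl (2E,6S)-3,7-dimethyl-6-(4,4,5,5-tetramethyl-1,3,2-dioxaborolan-2-yl)octa-2,7-dienoate
Conditions: B2pin2, CuCl (5 mol%), KOt-Bu (5 mol%), (R,R)-2,3-bis(tert-butylmethylphosphino)quinoxaline (5 mol%), THF, 0 °C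
Reagents that add atoms: bis(pinacolato)diboron, CC1(C)OB(OC1(C)C)B1OC(C)(C)C(C)(C)O1
Why: Copper–boryl γ-selective allylic substitution (borylcupration of the olefin, then β-elimination of the carbonate) should place boron on C9 and create the 1,1-disubstituted C7=C8 olefin, the chiral bisphosphine setting C9.

Step 13
Reactants: 11 epoxy enal; 15 (S)-allylboronate
Product: 17 methyl 19-[(tert-butyldiphenylsilyl)oxy]-3β,6α-dihydroxylabda-8,13E-dien-15-oate, via open-chain C6 pinacol borate 16 (not isolated)
Conditions: 15 (1.2 equiv), toluene, 50 °C; then CH2Cl2, SnCl4 (3 equiv), −78 to −30 °C; aq. NaHCO3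
Reagents that add atoms: none
Why: The (S)-boronate should add to the enal through a closed Zimmerman–Traxler-type chair (α-substituted allylboronate addition; alkenyl residue equatorial, C11 chain axial), forming C6–C7 and giving the 6S borate 16 with a (Z)-C8=C9 olefin. SnCl4 then opens the epoxide at its tertiary carbon C4 with anti attack by C5 of the C5=C10 olefin, C9 of the C8=C9 olefin captures the C10 cation, and the C8 cation loses the C9 proton; the closest known reaction type is the Stork–Eschenmoser-type epoxide-initiated cationic polyene cyclization. Ring A closes 6-endo at the epoxide and 6-endo-trig at the olefin, and ring B closes 6-endo-trig, both in one chair–chair fold. C3 keeps the epoxide configuration, C4 is inverted so that CH2OSi becomes axial (β), the E olefin places H-5 and the C10 methyl trans, and the 3S epoxide fixes the absolute sense of the fold. C6 is set by the C–B stereocenter and its borate sits equatorial in this fold. The step needs the Lewis acid to ionize the epoxide and not the allylic C6–O bond, Markovnikov attack at both olefins (the enoate olefin is inert), and proton loss toward C9, which removes the axial C11 chain of the Z-derived cation and gives the tetrasubstituted olefin under the equilibrating conditions.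

Step 14
Reactants: 17 3β,6α-diol
Product: 18 methyl 19-[(tert-butyldiphenylsilyl)oxy]-3,6-dioxolabda-8,13E-dien-15-oate
Conditions: Dess–Martin periodinane, NaHCO3, CH2Cl2, 0 °C to rt
Reagents that add atoms: none
Why: Dess–Martin oxidation under buffered, non-basic conditions should convert both equatorial carbinols into ketones without moving the β,γ-olefin into conjugation or epimerizing C5.

Step 15
Reactants: 18 3,6-dione
Product: 19 methyl 19-[(tert-butyldiphenylsilyl)oxy]-3α,6β-dihydroxylabda-8,13E-dien-15-oate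
Conditions: LiBH(s-Bu)3, THF, −78 °C; H2O
Reagents that add atoms: none
Why: The bulky borohydride should attack the C3 ketone from the equatorial direction (axial 3α-OH) and the C6 ketone from the α face, the β face being blocked by the C10 methyl and C19 groups (axial 6β-OH); the β,β-disubstituted enoate is not reduced at −78 °C.

Step 16
Reactants: 19 3α,6β-diol
Product: 21 3α,6β,19-trihydroxylabda-8,13E-dien-15-oic acid, via methyl ester triol 20 (not isolated)
Conditions: Bu4NF, THF, 40 °C; then LiOH, MeOH–H2O, 40 °C; 1 M HCl to pH 3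
Reagents that add atoms: lithium hydroxide (oxygen of the carboxyl OH), [Li+].[OH-]
Why: Fluoride cleaves the silyl ether and hydroxide saponifies the methyl ester in the same flask; acidification should give the acid with all stereocenters untouched.

**Compound list**

1 | geraniol, (2E)-3,7-dimethylocta-2,6-dien-1-ol | OC/C=C(C)/CCC=C(C)C | starting material
2 | geranyl 4-methoxybenzyl ether | COc1ccc(COC/C=C(C)/CCC=C(C)C)cc1 | intermediate
3 | (E)-6,7-epoxygeranyl 4-methoxybenzyl ether (racemic) | COc1ccc(COC/C=C(C)/CCC2OC2(C)C)cc1 | intermediate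
4 | (4E)-6-[(4-methoxybenzyl)oxy]-4-methylhex-4-enal | COc1ccc(COC/C=C(C)/CCC=O)cc1 | intermediate
5 | methyl 2-[bis(2,2,2-trifluoroethoxy)phosphoryl]propanoate | COC(=O)C(C)P(=O)(OCC(F)(F)F)OCC(F)(F)F | starting material
6 | methyl (2Z,6E)-8-[(4-methoxybenzyl)oxy]-2,6-dimethylocta-2,6-dienoate | COc1ccc(COC/C=C(C)/CC/C=C(C)\C(=O)OC)cc1 | intermediate
7 | (2Z,6E)-8-[(4-methoxybenzyl)oxy]-2,6-dimethylocta-2,6-dien-1-ol | COc1ccc(COC/C=C(C)/CC/C=C(C)\CO)cc1 | intermediate
8 | [(2R,3S)-3-{(3E)-5-[(4-methoxybenzyl)oxy]-3-methylpent-3-en-1-yl}-2-methyloxiran-2-yl]methanol | COc1ccc(COC/C=C(C)/CC[C@@H]2O[C@]2(C)CO)cc1 | intermediate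
9 | tert-butyldiphenylsilyl ether of 8 | COc1ccc(COC/C=C(C)/CC[C@@H]2O[C@]2(C)CO[Si](c3ccccc3)(c3ccccc3)C(C)(C)C)cc1 | intermediate
10 | (2E)-5-[(2S,3R)-3-({[tert-butyl(diphenyl)silyl]oxy}methyl)-3-methyloxiran-2-yl]-3-methylpent-2-en-1-ol | OC/C=C(C)/CC[C@@H]1O[C@]1(C)CO[Si](c2ccccc2)(c2ccccc2)C(C)(C)C | intermediate
11 | (2E)-5-[(2S,3R)-3-({[tert-butyl(diphenyl)silyl]oxy}methyl)-3-methyloxiran-2-yl]-3-methylpent-2-enal | O=C/C=C(C)/CC[C@@H]1O[C@]1(C)CO[Si](c2ccccc2)(c2ccccc2)C(C)(C)C | intermediate
12 | methyl (2E)-3,7-dimethylocta-2,6-dienoate (methyl geranate) | COC(=O)/C=C(C)/CCC=C(C)C | starting material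
13 | methyl (2E,6E)-8-hydroxy-3,7-dimethylocta-2,6-dienoate | COC(=O)/C=C(C)/CC/C=C(C)/CO | intermediate
14 | methyl (2E,6E)-8-[(methoxycarbonyl)oxy]-3,7-dimethylocta-2,6-dienoate | COC(=O)/C=C(C)/CC/C=C(C)/COC(=O)OC | intermediate
15 | methyl (2E,6S)-3,7-dimethyl-6-(4,4,5,5-tetramethyl-1,3,2-dioxaborolan-2-yl)octa-2,7-dienoate | C=C(C)[C@@H](B1OC(C)(C)C(C)(C)O1)CC/C(C)=C/C(=O)OC | intermediate
16 | methyl (2E,6Z,9S,10E)-13-[(2S,3R)-3-({[tert-butyl(diphenyl)silyl]oxy}methyl)-3-methyloxiran-2-yl]-3,7,11-trimethyl-9-[(4,4,5,5-tetramethyl-1,3,2-dioxaborolan-2-yl)oxy]trideca-2,6,10-trienoate (open-chain C6 pinacol borate, 6S in labdane numbering) | COC(=O)/C=C(C)/CC/C=C(C)\C[C@H](OB1OC(C)(C)C(C)(C)O1)/C=C(C)/CC[C@@H]2O[C@]2(C)CO[Si](c3ccccc3)(c3ccccc3)C(C)(C)C | intermediate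
17 | methyl 19-[(tert-butyldiphenylsilyl)oxy]-3β,6α-dihydroxylabda-8,13E-dien-15-oate | CC1=C(CC/C(C)=C/C(=O)OC)[C@@]2(C)CC[C@H](O)[C@](C)(CO[Si](c3ccccc3)(c3ccccc3)C(C)(C)C)[C@@H]2[C@@H](O)C1 | intermediate
18 | methyl 19-[(tert-butyldiphenylsilyl)oxy]-3,6-dioxolabda-8,13E-dien-15-oate | CC1=C(CC/C(C)=C/C(=O)OC)[C@@]2(C)CCC(=O)[C@](C)(CO[Si](c3ccccc3)(c3ccccc3)C(C)(C)C)[C@@H]2C(=O)C1 | intermediate
19 | methyl 19-[(tert-butyldiphenylsilyl)oxy]-3α,6β-dihydroxylabda-8,13E-dien-15-oate | CC1=C(CC/C(C)=C/C(=O)OC)[C@@]2(C)CC[C@@H](O)[C@](C)(CO[Si](c3ccccc3)(c3ccccc3)C(C)(C)C)[C@@H]2[C@H](O)C1 | intermediate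
20 | methyl 3α,6β,19-trihydroxylabda-8,13E-dien-15-oate | CC1=C(CC/C(C)=C/C(=O)OC)[C@@]2(C)CC[C@@H](O)[C@](C)(CO)[C@@H]2[C@H](O)C1 | intermediate
21 | 3α,6β,19-trihydroxylabda-8,13E-dien-15-oic acid | CC1=C(CC/C(C)=C/C(=O)O)[C@@]2(C)CC[C@@H](O)[C@](C)(CO)[C@@H]2[C@H](O)C1 | target

**Step count.** Total: 16 steps. Longest linear sequence: 13 steps (steps 1–9 and 13–16); steps 10–12 make the second fragment.

**Steps most likely to fail**

Step 13. The C8 cation may lose its proton toward C7 or C17 instead of C9, so that olefin regioisomers form; ionization of the allylic C6–O bond by the Lewis acid may also compete with epoxide opening. The fallback sets the olefin position through the C6 ketone instead of through the cation. It sets out from 16, which is cyclized with MeAlCl2 in CH2Cl2 at −78 °C (irreversible proton removal) to the kinetic exocyclic olefin, methyl 19-[(tert-butyldiphenylsilyl)oxy]-3β,6α-dihydroxy-9-epi-labda-8(17),13E-dien-15-oate F1. Dess–Martin oxidation gives the β,γ-unsaturated dione methyl 19-[(tert-butyldiphenylsilyl)oxy]-3,6-dioxo-9-epi-labda-8(17),13E-dien-15-oate F2. DBU in CH2Cl2 moves the olefin into conjugation and equilibrates C9, giving methyl 19-[(tert-butyldiphenylsilyl)oxy]-3,6-dioxolabda-7,13E-dien-15-oate F3; any 7-ene formed in the cyclization converges on the same compound. KOt-Bu in t-BuOH then forms the more substituted extended dienolate, and kinetic α-protonation at C7 with aqueous AcOH deconjugates the enone. The fallback comes back to the route at 18.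

Step 12. The copper–boryl species may add to the enoate in a conjugate sense, and enantioface control on the trisubstituted olefin may be poor. The fallback gives up reagent control at C6 and relies on stereoconvergence. It sets out from 14: achiral catalysis (CuCl, KOt-Bu, 4,5-bis(diphenylphosphino)-9,9-dimethylxanthene, B2pin2, THF) gives racemic methyl (2E)-3,7-dimethyl-6-(4,4,5,5-tetramethyl-1,3,2-dioxaborolan-2-yl)octa-2,7-dienoate F4. In step 13 its S half gives 17 as planned. Its R half gives the 6R epimer of the open-chain borate F5 and from it methyl 19-[(tert-butyldiphenylsilyl)oxy]-3β,6β-dihydroxylabda-8,13E-dien-15-oate F6, whose axial borate should slow the ring closure. Compounds 17 and F6 are oxidized together in step 14, where C6 becomes a ketone, and the fallback comes back to the route at 18.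

Step 15. Hydride may attack C3 from the axial direction because the equatorial path passes the bulky axial CH2OSi group, which would give the 3β alcohol. The fallback reverses the order of the last operations so that the reduction is run on a less hindered substrate. It sets out from 18: Bu4NF buffered with AcOH in THF gives methyl 19-hydroxy-3,6-dioxolabda-8,13E-dien-15-oate F7, and LiBH(s-Bu)3 in THF at −78 °C then reduces both ketones. The fallback comes back to the route at 20, which is saponified as in the second stage of step 16.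

**Further compounds**

F1 | step 13 | methyl 19-[(tert-butyldiphenylsilyl)oxy]-3β,6α-dihydroxy-9-epi-labda-8(17),13E-dien-15-oate | C=C1[C@@H](CC/C(C)=C/C(=O)OC)[C@@]2(C)CC[C@H](O)[C@](C)(CO[Si](c3ccccc3)(c3ccccc3)C(C)(C)C)[C@@H]2[C@@H](O)C1
F2 | step 13 | methyl 19-[(tert-butyldiphenylsilyl)oxy]-3,6-dioxo-9-epi-labda-8(17),13E-dien-15-oate | C=C1[C@@H](CC/C(C)=C/C(=O)OC)[C@@]2(C)CCC(=O)[C@](C)(CO[Si](c3ccccc3)(c3ccccc3)C(C)(C)C)[C@@H]2C(=O)C1
F3 | step 13 | methyl 19-[(tert-butyldiphenylsilyl)oxy]-3,6-dioxolabda-7,13E-dien-15-oate | CC1[C@H](CC/C(C)=C/C(=O)OC)[C@@]2(C)CCC(=O)[C@](C)(CO[Si](c3ccccc3)(c3ccccc3)C(C)(C)C)[C@@H]2C(=O)C=1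
F4 | step 12 | racemic methyl (2E)-3,7-dimethyl-6-(4,4,5,5-tetramethyl-1,3,2-dioxaborolan-2-yl)octa-2,7-dienoate | C=C(C)C(B1OC(C)(C)C(C)(C)O1)CC/C(C)=C/C(=O)OC
F5 | step 12 | 6R epimer of the open-chain C6 pinacol borate 16 | COC(=O)/C=C(C)/CC/C=C(C)\C[C@@H](OB1OC(C)(C)C(C)(C)O1)/C=C(C)/CC[C@@H]2O[C@]2(C)CO[Si](c3ccccc3)(c3ccccc3)C(C)(C)C
F6 | step 12 | methyl 19-[(tert-butyldiphenylsilyl)oxy]-3β,6β-dihydroxylabda-8,13E-dien-15-oate | CC1=C(CC/C(C)=C/C(=O)OC)[C@@]2(C)CC[C@H](O)[C@](C)(CO[Si](c3ccccc3)(c3ccccc3)C(C)(C)C)[C@@H]2[C@H](O)C1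
F7 | step 15 | methyl 19-hydroxy-3,6-dioxolabda-8,13E-dien-15-oate | CC1=C(CC/C(C)=C/C(=O)OC)[C@@]2(C)CCC(=O)[C@](C)(CO)[C@@H]2C(=O)C1
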